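## Retrosynthetic overview

- The C7=C8 bond is cut by a Wittig disconnection into a C10 ring lactol (12) and a C30 polyenyl phosphonium salt (19); 19 comes from geranyl bromide and the C20 dialdehyde 15.
- The strategy rests on this feature: on the cyclopentane ring (C2–C6) the exocyclic carbons C7 (on C6) and C1 (on C2) are cis on adjacent ring carbons, and C7 is trans to the C5 oxygen. At the lactol/lactone stage they are bridged as C7–O–C1, which a retro-Baeyer–Villiger step turns into a C7–C1 bond of a cyclobutanone.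
- The cyclobutane (C6–C7–C1–C2) is cut by a [2+2] photocycloaddition into enone 4 (C3=O, C2=C6, silyloxy at C5) and ketene acetal 5; this forms C6–C7 and C2–C1 in one operation.
- Enone 4 comes from (R)-linalool by ring-closing metathesis, silylation and allylic oxidation; C5 of linalool is the only source of absolute configuration.
- Ring order: cyclopentene (step 1), then the cyclobutane (step 4), which is expanded to the γ-lactone (step 6) and opened in the olefination (step 14).

Key step: step 4

Remark: ring atoms carry carotenoid numbers (C1 = carbinol carbon of CMe2OH, ring C2–C6, C5 = C(CH3)O, C7 on C6, chain from C8); ketene acetal 5 and crocetin dialdehyde 15 are taken as purchasable building blocks.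

## Route

Step 1
Reactants: 1 (R)-(−)-linalool
Product: 2 (1R)-1-methylcyclopent-2-en-1-ol
Conditions: second-generation Grubbs catalyst RuCl2(=CHPh)(H2IMes)(PCy3) (0.5 mol%), CH2Cl2, rt to 40 °C, Ar sweep
Reagents that add atoms: none
Why: Ring-closing metathesis between the vinyl group and the trisubstituted alkene, helped by the free tertiary allylic hydroxyl, should close the cyclopentene and expel isobutene without touching the carbinol stereocentre (later C5).

Step 2
Reactants: 2 (1R)-1-methylcyclopent-2-en-1-ol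
Product: 3 triethyl{[(1R)-1-methylcyclopent-2-en-1-yl]oxy}silane
Conditions: Et3SiOTf, 2,6-lutidine, CH2Cl2, −78 to 0 °C
Reagents that add atoms: triethylsilyl trifluoromethanesulfonate, CC[Si](CC)(CC)OS(=O)(=O)C(F)(F)F
Why: Silylation with a silyl triflate under lutidine buffering should protect the hindered tertiary alcohol without ionising the allylic C–O bond.

Step 3
Reactants: 3 triethyl{[(1R)-1-methylcyclopent-2-en-1-yl]oxy}silane
Product: 4 (4R)-4-methyl-4-(triethylsilyloxy)cyclopent-2-en-1-one
Conditions: CrO3, 3,5-dimethylpyrazole, CH2Cl2, −20 °C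
Reagents that add atoms: chromium trioxide, O=[Cr](=O)=O
Why: Allylic oxidation by the hexavalent chromium–pyrazole complex should convert the only allylic CH2 (C3) into the ketone, because the other allylic position is the quaternary carbinol carbon and the alkene carbon next to it is too shielded for transposed oxygenation.

Step 4
Reactants: 4 (4R)-4-methyl-4-(triethylsilyloxy)cyclopent-2-en-1-one; 5 1,1-dimethoxy-2-methylprop-1-ene
Product: 6 (1R,4R,5R)-6,6-dimethoxy-4,7,7-trimethyl-4-(triethylsilyloxy)bicyclo[3.2.0]heptan-2-one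
Conditions: hν (366 nm, Pyrex), 5 (8 equiv), CH2Cl2, −40 °C, Ar; Et3N-buffered work-up
Reagents that add atoms: none
Why: Excitation (n→π*) and intersystem crossing give the triplet enone, whose β-carbon C6 bonds to the acetal carbon C7 of the electron-rich alkene; the triplet 1,4-diradical (α-keto radical at C2, tertiary radical at C1) then undergoes spin inversion and couples C2 with C1. The closest known reaction is the head-to-tail [2+2] photocycloaddition of cyclopentenones and cyclohexenones with 1,1-dialkoxyalkenes. The four-membered ring (C6–C7–C1–C2) is closed by radical–radical recombination, and a cyclobutane fused to a cyclopentanone can only be cis-fused, which fixes C2 relative to C6 and places C1 and C7 on the same face. C6 is set by the face of approach: the Et3SiO group on the adjacent quaternary C5 sweeps more space over C6 than the methyl group and its oxygen repels the oxygen-rich alkene, so C7 should enter anti to it and cis to the C5 methyl, the absolute configuration thus deriving from C5 of linalool. The step needs head-to-tail regiochemistry, favoured by the donor polarisation of the ketene acetal and by the smaller C(OMe)2 end sitting next to the quaternary C5, and it needs cyclobutane formation to outrun enone dimerisation and oxetane formation, which excess alkene, low temperature and long-wavelength light should secure.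

Step 5
Reactants: 6 (1R,4R,5R)-6,6-dimethoxy-4,7,7-trimethyl-4-(triethylsilyloxy)bicyclo[3.2.0]heptan-2-one
Product: 7 (1R,4R,5R)-4,7,7-trimethyl-4-(triethylsilyloxy)bicyclo[3.2.0]heptane-2,6-dione
Conditions: 10% aq. oxalic acid on SiO2, CH2Cl2, rt
Reagents that add atoms: water, O
Why: Mild acid-catalysed acetal hydrolysis should unmask the cyclobutanone at C7 while the tertiary silyl ether and the β-silyloxy ketone survive the weak acid, and the cis ring fusion protects C6 and C2 from epimerisation.

Step 6
Reactants: 7 (1R,4R,5R)-4,7,7-trimethyl-4-(triethylsilyloxy)bicyclo[3.2.0]heptane-2,6-dione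
Product: 8 (1R,5R,8R)-4,4,8-trimethyl-8-(triethylsilyloxy)-3-oxabicyclo[3.3.0]octane-2,6-dione
Conditions: mCPBA (1.1 equiv), NaHCO3, CH2Cl2, 0 °C
Reagents that add atoms: 3-chloroperoxybenzoic acid, OOC(=O)c1cccc(Cl)c1
Why: In this Baeyer–Villiger oxidation ring strain should make the cyclobutanone react far faster than the cyclopentanone at C3, and the quaternary C1 should migrate in preference to the methine C6 (further deactivated by the C5 oxygen), inserting oxygen between C7 and C1 to give the cis-fused γ-lactone.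

Step 7
Reactants: 8 (1R,5R,8R)-4,4,8-trimethyl-8-(triethylsilyloxy)-3-oxabicyclo[3.3.0]octane-2,6-dione
Product: 9 p-toluenesulfonylhydrazone of 8 at the C6 ketone (carotenoid C3)
Conditions: TsNHNH2, AcOH (cat.), EtOH, 50 °C
Reagents that add atoms: p-toluenesulfonohydrazide, Cc1ccc(cc1)S(=O)(=O)NN
Why: Hydrazone condensation should occur at the only ketone, the lactone being inert, and β-elimination of the lactone oxygen from C1 is disfavoured because the C1–O bond lies close to the nodal plane of any enol or ene-hydrazine at C2=C3 in the fused ring.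

Step 8
Reactants: 9 p-toluenesulfonylhydrazone of 8
Product: 11 (1R,5R,8R)-4,4,8-trimethyl-8-(triethylsilyloxy)-3-oxabicyclo[3.3.0]octan-2-one, via alkyldiazene 10 (not isolated)
Conditions: catecholborane, CHCl3, 0 °C to rt; then NaOAc·3H2O, reflux
Reagents that add atoms: none
Why: In this catecholborane variant of the tosylhydrazone reduction, hydride adds to the C=N bond, acetate induces loss of sulfinate to give the diazene, and the diazene loses N2 to leave CH2 at C3, under conditions that spare the lactone and the silyl ether.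

Step 9
Reactants: 11 (1R,5R,8R)-4,4,8-trimethyl-8-(triethylsilyloxy)-3-oxabicyclo[3.3.0]octan-2-one
Product: 12 (1R,5R,8R)-4,4,8-trimethyl-8-(triethylsilyloxy)-3-oxabicyclo[3.3.0]octan-2-ol (lactol, both anomers)
Conditions: i-Bu2AlH (1.1 equiv), CH2Cl2, −78 °C; aq. KNaC4H4O6
Reagents that add atoms: none
Why: Partial reduction of the γ-lactone should stop at the tetrahedral aluminium alkoxide at low temperature, and the gem-dimethyl group next to the ring oxygen keeps the product closed as the lactol.

Step 10
Reactants: 13 geranyl bromide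
Product: 14 diethyl [(2E)-3,7-dimethylocta-2,6-dien-1-yl]phosphonate
Conditions: P(OEt)3, neat, 120 °C
Reagents that add atoms: triethyl phosphite, CCOP(OCC)OCC
Why: The Michaelis–Arbuzov reaction of the primary allylic bromide should proceed by substitution at the unhindered CH2 and keep the 2E geometry.

Step 11
Reactants: 14 diethyl [(2E)-3,7-dimethylocta-2,6-dien-1-yl]phosphonate; 15 crocetin dialdehyde
Product: 17 (2E,4E,6E,8E,10E,12E,14E,16E,18E)-2,6,11,15,19,23-hexamethyltetracosa-2,4,6,8,10,12,14,16,18,22-decaenal (C30 aldehyde), via phosphonate carbanion 16 (not isolated)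
Conditions: NaN(SiMe3)2, THF, −78 °C; then 15 (3 equiv), THF/CH2Cl2, −78 °C to rt; excess 15 recovered
Reagents that add atoms: none
Why: Horner–Wadsworth–Emmons olefination with the allylic phosphonate anion should give the E alkene through reversible addition, and the excess of the symmetrical dialdehyde should hold the reaction at mono-olefination.

Step 12
Reactants: 17 C30 aldehyde
Product: 18 (2E,4E,6E,8E,10E,12E,14E,16E,18E)-2,6,11,15,19,23-hexamethyltetracosa-2,4,6,8,10,12,14,16,18,22-decaen-1-ol (C30 alcohol)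
Conditions: NaBH4, EtOH/CH2Cl2, 0 °C, dark
Reagents that add atoms: none
Why: Borohydride should reduce the α-methyl polyenal by 1,2-addition only, leaving the polyene untouched.

Step 13
Reactants: 18 C30 alcohol
Product: 19 [(2E,4E,6E,8E,10E,12E,14E,16E,18E)-2,6,11,15,19,23-hexamethyltetracosa-2,4,6,8,10,12,14,16,18,22-decaen-1-yl]triphenylphosphonium bromide
Conditions: PPh3·HBr, MeOH/CH2Cl2, rt, dark
Reagents that add atoms: triphenylphosphine hydrobromide, Br.c1ccc(cc1)P(c1ccccc1)c1ccccc1
Why: Acid ionises the allylic alcohol to a delocalised polyenyl cation that triphenylphosphine should capture at the unhindered terminal carbon C8, the usual way carotenoid phosphonium salts are made.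

Step 14
Reactants: 12 lactol; 19 C30 phosphonium bromide
Product: 23 (all-E,2R,5R,6R)-5-O-triethylsilyl-2,6-cyclolycopene-1,5-diol, via C30 ylide 20 (not isolated), via hydroxy aldehyde 21 (not isolated), via 7Z isomer 22 (not isolated)
Conditions: 19 (1.5 equiv), NaN(SiMe3)2, THF, −78 to 0 °C; add 12 pre-treated with NaN(SiMe3)2 (1 equiv), −78 °C to rt; work-up; I2 (1 mol%), hexane/CH2Cl2, rt, diffuse light
Reagents that add atoms: none
Why: Wittig olefination of the lactol through its open hydroxy-aldehyde form should build C7=C8 as an E/Z mixture typical of a semistabilised ylide, and iodine-catalysed equilibration should convert the strained 7Z isomer into the E isomer, while the silyl ether on C5 blocks retro-aldol cleavage of the β-oxygenated aldehyde.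

Step 15
Reactants: 23 5-O-triethylsilyl ether
Product: 24 (all-E,2R,5R,6R)-2,6-cyclolycopene-1,5-diol, that is (1R,2R,3R)-3-(2-hydroxypropan-2-yl)-1-methyl-2-[(1E,3E,5E,7E,9E,11E,13E,15E,17E,19E)-3,7,12,16,20,24-hexamethylpentacosa-1,3,5,7,9,11,13,15,17,19,23-undecaenyl]cyclopentan-1-ol (target)
Conditions: Bu4NF, THF, rt, dark, Ar
Reagents that add atoms: none
Why: Fluoride-induced cleavage of the tertiary triethylsilyl ether should free the C5 hydroxyl under conditions to which the polyene and the tertiary alcohols are inert.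

## Compound list

1 | (R)-(−)-linalool, (3R)-3,7-dimethylocta-1,6-dien-3-ol | CC(C)=CCC[C@@](C)(O)C=C | starting material
2 | (1R)-1-methylcyclopent-2-en-1-ol | C[C@]1(O)C=CCC1 | intermediate
3 | triethyl{[(1R)-1-methylcyclopent-2-en-1-yl]oxy}silane | C[C@]1(O[Si](CC)(CC)CC)C=CCC1 | intermediate
4 | (4R)-4-methyl-4-(triethylsilyloxy)cyclopent-2-en-1-one | C[C@]1(O[Si](CC)(CC)CC)C=CC(=O)C1 | intermediate
5 | 1,1-dimethoxy-2-methylprop-1-ene | COC(OC)=C(C)C | starting material
6 | (1R,4R,5R)-6,6-dimethoxy-4,7,7-trimethyl-4-(triethylsilyloxy)bicyclo[3.2.0]heptan-2-one (cis-fused, acetal carbon trans to the silyloxy group) | COC1(OC)[C@@H]2[C@H](C1(C)C)C(=O)C[C@@]2(C)O[Si](CC)(CC)CC | intermediate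
7 | (1R,4R,5R)-4,7,7-trimethyl-4-(triethylsilyloxy)bicyclo[3.2.0]heptane-2,6-dione | O=C1[C@@H]2[C@H](C1(C)C)C(=O)C[C@@]2(C)O[Si](CC)(CC)CC | intermediate
8 | (1R,5R,8R)-4,4,8-trimethyl-8-(triethylsilyloxy)-3-oxabicyclo[3.3.0]octane-2,6-dione (cis-fused keto γ-lactone) | O=C1[C@@H]2[C@H](C(C)(C)O1)C(=O)C[C@@]2(C)O[Si](CC)(CC)CC | intermediate
9 | p-toluenesulfonylhydrazone of 8 at the C6 ketone (ring configuration as in 8) | O=C1[C@@H]2[C@H](C(C)(C)O1)C(=NNS(=O)(=O)c3ccc(C)cc3)C[C@@]2(C)O[Si](CC)(CC)CC | intermediate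
10 | 6-diazenyl-4,4,8-trimethyl-8-(triethylsilyloxy)-3-oxabicyclo[3.3.0]octan-2-one (alkyldiazene, ring configuration as in 8) | O=C1[C@@H]2[C@H](C(C)(C)O1)C(N=N)C[C@@]2(C)O[Si](CC)(CC)CC | intermediate
11 | (1R,5R,8R)-4,4,8-trimethyl-8-(triethylsilyloxy)-3-oxabicyclo[3.3.0]octan-2-one | O=C1[C@@H]2[C@H](C(C)(C)O1)CC[C@@]2(C)O[Si](CC)(CC)CC | intermediate
12 | (1R,5R,8R)-4,4,8-trimethyl-8-(triethylsilyloxy)-3-oxabicyclo[3.3.0]octan-2-ol (lactol, both anomers) | OC1[C@@H]2[C@H](C(C)(C)O1)CC[C@@]2(C)O[Si](CC)(CC)CC | intermediate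
13 | geranyl bromide, (2E)-1-bromo-3,7-dimethylocta-2,6-diene | CC(C)=CCC/C(C)=C/CBr | starting material
14 | diethyl [(2E)-3,7-dimethylocta-2,6-dien-1-yl]phosphonate | CC(C)=CCC/C(C)=C/CP(=O)(OCC)OCC | intermediate
15 | crocetin dialdehyde, (2E,4E,6E,8E,10E,12E,14E)-2,6,11,15-tetramethylhexadeca-2,4,6,8,10,12,14-heptaenedial | O=C/C(C)=C/C=C/C(C)=C/C=C/C=C(C)/C=C/C=C(C)/C=O | starting material
16 | sodium salt of the α-carbanion of phosphonate 14 | CC(C)=CCC/C(C)=C/[CH-]P(=O)(OCC)OCC.[Na+] | intermediate
17 | (2E,4E,6E,8E,10E,12E,14E,16E,18E)-2,6,11,15,19,23-hexamethyltetracosa-2,4,6,8,10,12,14,16,18,22-decaenal (C30 aldehyde) | CC(C)=CCC/C(C)=C/C=C/C(C)=C/C=C/C(C)=C/C=C/C=C(C)/C=C/C=C(C)/C=O | intermediate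
18 | (all-E)-2,6,11,15,19,23-hexamethyltetracosa-2,4,6,8,10,12,14,16,18,22-decaen-1-ol (C30 alcohol) | CC(C)=CCC/C(C)=C/C=C/C(C)=C/C=C/C(C)=C/C=C/C=C(C)/C=C/C=C(C)/CO | intermediate
19 | [(all-E)-2,6,11,15,19,23-hexamethyltetracosa-2,4,6,8,10,12,14,16,18,22-decaen-1-yl]triphenylphosphonium bromide | CC(C)=CCC/C(C)=C/C=C/C(C)=C/C=C/C(C)=C/C=C/C=C(C)/C=C/C=C(C)/C[P+](c1ccccc1)(c1ccccc1)c1ccccc1.[Br-] | intermediate
20 | C30 ylide, the triphenylphosphorane formed from 19 | CC(C)=CCC/C(C)=C/C=C/C(C)=C/C=C/C(C)=C/C=C/C=C(C)/C=C/C=C(C)/C=P(c1ccccc1)(c1ccccc1)c1ccccc1 | intermediate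
21 | (1R,2R,5R)-2-(2-hydroxypropan-2-yl)-5-methyl-5-(triethylsilyloxy)cyclopentane-1-carbaldehyde (open form of 12) | O=C[C@@H]1[C@H](C(C)(C)O)CC[C@@]1(C)O[Si](CC)(CC)CC | intermediate
22 | 7Z isomer of 23 | CC(C)=CCC/C(C)=C/C=C/C(C)=C/C=C/C(C)=C/C=C/C=C(C)/C=C/C=C(C)/C=C\[C@@H]1[C@H](C(C)(C)O)CC[C@@]1(C)O[Si](CC)(CC)CC | intermediate
23 | (all-E,2R,5R,6R)-5-O-triethylsilyl-2,6-cyclolycopene-1,5-diol | CC(C)=CCC/C(C)=C/C=C/C(C)=C/C=C/C(C)=C/C=C/C=C(C)/C=C/C=C(C)/C=C/[C@@H]1[C@H](C(C)(C)O)CC[C@@]1(C)O[Si](CC)(CC)CC | intermediate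
24 | (all-E,2R,5R,6R)-2,6-cyclolycopene-1,5-diol | CC(C)=CCC/C(C)=C/C=C/C(C)=C/C=C/C(C)=C/C=C/C=C(C)/C=C/C=C(C)/C=C/[C@@H]1[C@H](C(C)(C)O)CC[C@@]1(C)O | target

## Step count and risks

Total step count: 15. Longest linear sequence: 11 (steps 1 to 9, 14 and 15).

Steps most likely to fail:

1. Step 4. The alkene may approach the enone mainly from the face syn to the silyloxy group, the methyl group then acting as the larger neighbour of C6; the whole ring configuration would be set wrongly relative to C5. The fallback keeps the cycloaddition but lets C5 serve only as a removable control element and resets it afterwards. It sets out from ketene acetal 5 and returns at 6. The antipode (S)-(+)-linalool F1 is carried through the chemistry of steps 1 to 3 to (S)-1-methylcyclopent-2-en-1-ol F2, its triethylsilyl ether F3 and the (S)-enone F4. Irradiation of F4 with 5 should then give the syn adduct F5, which already has the C2 and C6 configuration of 6 but the opposite C5. DBU (toluene, 80 °C) eliminates triethylsilanol to the bicyclic enone F6. H2O2/NaOH (MeOH, 0 °C) should epoxidise F6 from the convex face opposite the cyclobutane to give the epoxy ketone F7. SmI2 (THF/MeOH, −78 °C) cleaves the C–O bond α to the ketone and gives the hydroxy ketone F8 with the C5 oxygen trans to C7. Et3SiOTf/2,6-lutidine converts F8 into 6.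

2. Step 8. Hydride transfer to the hindered hydrazone may stall, or the ene-hydrazine may expel the lactone oxygen before the diazene forms. The fallback replaces the diazene pathway by a radical deoxygenation; it sets out from 8 and returns at 11. NaBH4 (MeOH, −20 °C) reduces the ketone of 8 to the hydroxy lactone F9. PhOC(S)Cl/DMAP (MeCN) converts F9 into the phenyl thionocarbonate F10. Bu3SnH/AIBN (toluene, 90 °C) then removes the C–O bond in a Barton–McCombie deoxygenation to give 11; the C3 radical has no β-leaving group and no strained ring next to it.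

3. Step 14. The lactol may open too slowly, so that the basic ylide epimerises C6 or eliminates the β-silyloxy group of the transient aldehyde before olefination. The fallback uses a protected open-chain aldehyde that reacts at low temperature; it sets out from 11 and returns at 24. LiAlH4 (THF, 0 °C) reduces 11 to the diol F11. Et3SiOTf/2,6-lutidine gives the tris(triethylsilyl) ether F12. Swern conditions ((COCl)2, DMSO, then Et3N, −78 to −20 °C) cleave and oxidise only the primary silyl ether to the aldehyde F13. Wittig reaction of F13 with ylide 20 (from 19) at −78 °C, followed by iodine equilibration, gives the bis(triethylsilyl) ether F14. Bu4NF (THF) removes both silyl groups to give 24.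

## Further compounds

F1 | step 4 | (S)-(+)-linalool | CC(C)=CCC[C@](C)(O)C=C
F2 | step 4 | (1S)-1-methylcyclopent-2-en-1-ol | C[C@@]1(O)C=CCC1
F3 | step 4 | triethyl{[(1S)-1-methylcyclopent-2-en-1-yl]oxy}silane | C[C@@]1(O[Si](CC)(CC)CC)C=CCC1
F4 | step 4 | (4S)-4-methyl-4-(triethylsilyloxy)cyclopent-2-en-1-one | C[C@@]1(O[Si](CC)(CC)CC)C=CC(=O)C1
F5 | step 4 | (1R,4S,5R)-6,6-dimethoxy-4,7,7-trimethyl-4-(triethylsilyloxy)bicyclo[3.2.0]heptan-2-one (syn adduct, C4 epimer of 6) | COC1(OC)[C@@H]2[C@H](C1(C)C)C(=O)C[C@]2(C)O[Si](CC)(CC)CC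
F6 | step 4 | (1R,5R)-6,6-dimethoxy-4,7,7-trimethylbicyclo[3.2.0]hept-3-en-2-one | COC1(OC)[C@@H]2[C@H](C1(C)C)C(=O)C=C2C
F7 | step 4 | 3,4-epoxide of F6 with the oxygen on the face opposite the cyclobutane | COC1(OC)[C@@H]2[C@H](C1(C)C)C(=O)[C@H]3O[C@@]23C
F8 | step 4 | (1R,4R,5R)-4-hydroxy-6,6-dimethoxy-4,7,7-trimethylbicyclo[3.2.0]heptan-2-one | COC1(OC)[C@@H]2[C@H](C1(C)C)C(=O)C[C@@]2(C)O
F9 | step 8 | 6-hydroxy-4,4,8-trimethyl-8-(triethylsilyloxy)-3-oxabicyclo[3.3.0]octan-2-one (ring configuration as in 8, either C6 epimer) | O=C1[C@@H]2[C@H](C(C)(C)O1)C(O)C[C@@]2(C)O[Si](CC)(CC)CC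
F10 | step 8 | O-phenyl thiocarbonate of F9 | O=C1[C@@H]2[C@H](C(C)(C)O1)C(OC(=S)Oc3ccccc3)C[C@@]2(C)O[Si](CC)(CC)CC
F11 | step 14 | diol from reduction of 11, 2-[2-(hydroxymethyl)-3-methyl-3-(triethylsilyloxy)cyclopentyl]propan-2-ol (ring configuration as in 11) | OC[C@@H]1[C@H](C(C)(C)O)CC[C@@]1(C)O[Si](CC)(CC)CC
F12 | step 14 | tris(triethylsilyl) ether of F11 | CC[Si](CC)(CC)OC[C@@H]1[C@H](C(C)(C)O[Si](CC)(CC)CC)CC[C@@]1(C)O[Si](CC)(CC)CC
F13 | step 14 | 5-methyl-5-(triethylsilyloxy)-2-[2-(triethylsilyloxy)propan-2-yl]cyclopentane-1-carbaldehyde (ring configuration as in 11) | O=C[C@@H]1[C@H](C(C)(C)O[Si](CC)(CC)CC)CC[C@@]1(C)O[Si](CC)(CC)CC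
F14 | step 14 | (all-E,2R,5R,6R)-1,5-bis-O-triethylsilyl-2,6-cyclolycopene-1,5-diol | CC(C)=CCC/C(C)=C/C=C/C(C)=C/C=C/C(C)=C/C=C/C=C(C)/C=C/C=C(C)/C=C/[C@@H]1[C@H](C(C)(C)O[Si](CC)(CC)CC)CC[C@@]1(C)O[Si](CC)(CC)CC
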